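**Plan**

- Target: (2R)-2-[(12Z)-henicos-12-en-1-yl]-6-methyl-2,3-dihydro-4H-pyran-4-one; ring atoms O1, C2 (side chain), C3, C4 (C=O), C5, C6 (CH3).
- Enabling feature: C3–C4(=O)–C5 is an acetone unit whose two α-carbons are bonded to C2 (aldehyde oxidation level) and C6 (carboxylic acid oxidation level), both tied through O1. The ring is the cyclic enol ether of a δ-hydroxy-β-diketone, so an acetone 1,3-dinucleophile can be clipped between an aldehyde and an acetyl equivalent.
- Retrosynthesis: a tert-butoxycarbonyl helper is placed on C5 (removed last by acidolysis and decarboxylation). Then C2–C3, C5=C6 and O1–C6 are cut together to (13Z)-docos-13-enal, the bis-silyl dienol ether of tert-butyl acetoacetate and N,N-dimethylacetamide dimethyl acetal.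
- Forward: the C22 chain with its Z-alkene is taken intact from erucyl alcohol by oxidation; the diene is made by two silylations; the only ring forms in the three-component step; the helper is then removed.
- Stereochemistry: the single stereocentre C2 (R) arises in the key step from Si-face aldol addition under titanium–(S)-BINOL control; all later operations are acidic and never break the C2–O1 bond.

Key step: step 4

Remark: (S)-BINOL is taken as the ligand enantiomer that directs the dienolate to the Si face of an unbranched aliphatic aldehyde, by analogy with related titanium–BINOL carbonyl additions; the configuration would be checked at the hydroxy ketoester stage (chiral HPLC, MTPA esters) and the mirror-image ligand used if the sense proved opposite.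

**Step 1**
Reactants: 1 erucyl alcohol, (13Z)-docos-13-en-1-ol
Product: 2 (13Z)-docos-13-enal
Conditions: TEMPO (10 mol%), PhI(OAc)2 (1.1 equiv), CH2Cl2, rt
Reagents that add atoms: none
Why: The oxoammonium-mediated oxidation with PhI(OAc)2 as terminal oxidant should stop at the aldehyde in anhydrous CH2Cl2 and leave the isolated Z-alkene untouched (TEMPO/PhI(OAc)2 alcohol oxidation).

**Step 2**
Reactants: 3 tert-butyl acetoacetate
Product: 4 tert-butyl 3-(trimethylsilyloxy)but-2-enoate
Conditions: Me3SiCl, Et3N, hexane, rt
Reagents that add atoms: chlorotrimethylsilane, C[Si](C)(C)Cl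
Why: The readily enolised β-keto ester should be O-silylated under amine-base conditions to give the conjugated silyl enol ether (standard silyl enol ether formation), its double-bond geometry being of no consequence.

**Step 3**
Reactants: 4 tert-butyl 3-(trimethylsilyloxy)but-2-enoate
Product: 5 1-tert-butoxy-1,3-bis(trimethylsilyloxy)buta-1,3-diene
Conditions: LiN(i-Pr)2, THF, −78 °C; then Me3SiCl, −78 °C to 0 °C
Reagents that add atoms: chlorotrimethylsilane, C[Si](C)(C)Cl
Why: Kinetic deprotonation of the ester enolate position of the vinylogous carbonate followed by O-silylation should give the ketene silyl acetal–silyl enol ether diene (standard preparation of 1,3-bis(silyloxy)-1,3-dienes from β-keto esters).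

**Step 4**
Reactants: 2 (13Z)-docos-13-enal; 5 1-tert-butoxy-1,3-bis(trimethylsilyloxy)buta-1,3-diene; 6 N,N-dimethylacetamide dimethyl acetal
Product: 10 tert-butyl (2R)-2-[(12Z)-henicos-12-en-1-yl]-6-methyl-4-oxo-3,4-dihydro-2H-pyran-5-carboxylate, via bis-silylated aldol adduct 7 (not isolated), via hydroxy ketoester 8 (not isolated), via enaminone 9 (not isolated)
Conditions: 2 (1 equiv), 5 (1.5 equiv), Ti(OiPr)4 (8 mol%), (S)-BINOL (8 mol%), 4 Å MS, THF, −78 °C to rt; then MeOH, PPTS (cat.), rt, evaporate; then 6 (2.5 equiv), toluene, rt
Reagents that add atoms: none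
Why: The (S)-BINOL–Ti(OiPr)4 complex activates aldehyde 2 and the terminal carbon of diene 5 adds in a vinylogous Mukaiyama aldol reaction that forms C2–C3, after which methanolysis of the silylated adduct 7 unveils hydroxy ketoester 8. Amide acetal 6 then condenses at the doubly activated methylene between ketone and ester (Knoevenagel-type, forming the C5=C6 bond) to give enaminone 9, and the C2 hydroxyl displaces dimethylamine. The closest known reaction types are the titanium–BINOL aldol of acetoacetate-derived bis-silyl dienol ethers with aliphatic aldehydes and the Maitland–Japp-type cyclocondensation of δ-hydroxy-β-keto esters with amide acetals to dihydropyran-4-ones, here run in one flask. The pyranone ring closes by 6-endo-trig oxa-Michael addition of O1 to C6 followed by elimination of dimethylamine. The only new stereocentre, C2, is set by the chiral titanium complex, the (S)-ligand being expected to direct attack to the Si face of the aldehyde and give the R carbinol. The step needs γ-regioselectivity in the aldol, secured because the unsubstituted terminus of the bis-silyl dienol ether is its most nucleophilic carbon, and condensation at C5 in preference to C3, secured by the tert-butoxycarbonyl helper that makes C5 the most acidic site.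

**Step 5**
Reactants: 10 tert-butyl (2R)-2-[(12Z)-henicos-12-en-1-yl]-6-methyl-4-oxo-3,4-dihydro-2H-pyran-5-carboxylate
Product: 12 (2R)-2-[(12Z)-henicos-12-en-1-yl]-6-methyl-2,3-dihydro-4H-pyran-4-one (target), via pyranone carboxylic acid 11 (not isolated)
Conditions: TFA, CH2Cl2, 0 °C to rt; evaporate; then 1 M aq. HCl–THF, 50 °C
Reagents that add atoms: none
Why: Trifluoroacetic acid should cleave the tert-butyl ester by loss of 2-methylpropene, and in warm aqueous acid the vinylogous β-keto acid 11 should lose CO2 after reversible addition of water across C5=C6 makes C5 tetrahedral and then re-form the enol ether by dehydration, while the C2–O1 bond is never broken and the Z-alkene is inert (acid-mediated tert-butyl ester cleavage and β-keto acid decarboxylation).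

**Compound list**

1 | erucyl alcohol, (13Z)-docos-13-en-1-ol | CCCCCCCC/C=C\CCCCCCCCCCCCO | starting material
2 | (13Z)-docos-13-enal | CCCCCCCC/C=C\CCCCCCCCCCCC=O | intermediate
3 | tert-butyl acetoacetate (tert-butyl 3-oxobutanoate) | CC(=O)CC(=O)OC(C)(C)C | starting material
4 | tert-butyl 3-(trimethylsilyloxy)but-2-enoate (E/Z mixture, geometry inconsequential) | CC(O[Si](C)(C)C)=CC(=O)OC(C)(C)C | intermediate
5 | 1-tert-butoxy-1,3-bis(trimethylsilyloxy)buta-1,3-diene (geometry at C1=C2 inconsequential) | C=C(O[Si](C)(C)C)C=C(OC(C)(C)C)O[Si](C)(C)C | intermediate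
6 | N,N-dimethylacetamide dimethyl acetal (1,1-dimethoxy-N,N-dimethylethan-1-amine) | CC(OC)(OC)N(C)C | starting material
7 | tert-butyl (5R,17Z)-3,5-bis(trimethylsilyloxy)hexacosa-2,17-dienoate (C2=C3 geometry undefined) | CCCCCCCC/C=C\CCCCCCCCCCC[C@@H](O[Si](C)(C)C)CC(O[Si](C)(C)C)=CC(=O)OC(C)(C)C | intermediate (not isolated)
8 | tert-butyl (5R,17Z)-5-hydroxy-3-oxohexacos-17-enoate | CCCCCCCC/C=C\CCCCCCCCCCC[C@@H](O)CC(=O)CC(=O)OC(C)(C)C | intermediate (not isolated)
9 | tert-butyl (5R,17Z)-2-[1-(dimethylamino)ethylidene]-5-hydroxy-3-oxohexacos-17-enoate (enaminone geometry undefined) | CCCCCCCC/C=C\CCCCCCCCCCC[C@@H](O)CC(=O)C(=C(C)N(C)C)C(=O)OC(C)(C)C | intermediate (not isolated)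
10 | tert-butyl (2R)-2-[(12Z)-henicos-12-en-1-yl]-6-methyl-4-oxo-3,4-dihydro-2H-pyran-5-carboxylate | CCCCCCCC/C=C\CCCCCCCCCCC[C@@H]1CC(=O)C(C(=O)OC(C)(C)C)=C(C)O1 | intermediate
11 | (2R)-2-[(12Z)-henicos-12-en-1-yl]-6-methyl-4-oxo-3,4-dihydro-2H-pyran-5-carboxylic acid | CCCCCCCC/C=C\CCCCCCCCCCC[C@@H]1CC(=O)C(C(=O)O)=C(C)O1 | intermediate (not isolated)
12 | (2R)-2-[(12Z)-henicos-12-en-1-yl]-6-methyl-2,3-dihydro-4H-pyran-4-one | CCCCCCCC/C=C\CCCCCCCCCCC[C@@H]1CC(=O)C=C(C)O1 | target

**Step count**

Total steps: 5. Longest linear sequence: 4 steps (steps 2, 3, 4 and 5, from tert-butyl acetoacetate).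

**Steps most likely to fail**

Step 4. The titanium and binaphthol residues left from the aldol stage may interfere with the amide acetal, so that condensation at C5 and ring closure stay incomplete, and the amine set free may promote retro-aldol erosion of the carbinol before it is locked in the ring. The fallback sets out from 2 and gives up the three-component format and the ester helper. Acetylacetone is silylated twice (Me3SiOTf, Et3N) to 2,4-bis(trimethylsilyloxy)penta-1,3-diene F1. F1 is added to 2 under the same Ti(OiPr)4/(S)-BINOL catalysis and the adduct is methanolysed (MeOH, PPTS) to (6R,18Z)-6-hydroxyheptacos-18-ene-2,4-dione F2. Acid-catalysed cyclodehydration of F2 (TsOH, CH2Cl2, rt) closes the enol ether and comes back to the route at 12.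

Step 5. Decarboxylation of the vinylogous acid may stall because the carboxyl sits on an sp2 carbon, and prolonged heating in acid may cause dehydration or reversible ring opening with loss of stereochemical integrity. The fallback sets out from 8, isolated by chromatography after the methanolysis stage of step 4, and moves the loss of CO2 to an open-chain tetrahedral carbon before the ring exists. The carbinol is silylated (Et3SiCl, imidazole, CH2Cl2) to tert-butyl (5R,17Z)-3-oxo-5-(triethylsilyloxy)hexacos-17-enoate F3. C-acetylation of its magnesium enolate (MgCl2, pyridine, AcCl, CH2Cl2, 0 °C) should give tert-butyl (5R,17Z)-2-acetyl-3-oxo-5-(triethylsilyloxy)hexacos-17-enoate F4. Treatment of F4 with TFA in CH2Cl2 and gentle warming should remove the tert-butyl group, CO2 and the silyl ether and cyclodehydrate the resulting δ-hydroxy-β-diketone, coming back to the route at 12.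

Step 3. The ketene silyl acetal may be lost by protodesilylation during isolation, and the lithium dienolate may undergo competing C-silylation, so that the diene reaches step 4 in poor purity. The fallback sets out from 3 and omits both 4 and the lithium dienolate: double soft enolisation with Me3SiOTf (2.2 equiv) and Et3N in Et2O at 0 °C should silylate both enolisable positions in one flask. The ammonium triflate layer is separated and the crude diene used at once, coming back to the route at 5. No new compound is formed.

**Further compounds**

F1 | step 4 | 2,4-bis(trimethylsilyloxy)penta-1,3-diene | C=C(O[Si](C)(C)C)C=C(C)O[Si](C)(C)C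
F2 | step 4 | (6R,18Z)-6-hydroxyheptacos-18-ene-2,4-dione | CCCCCCCC/C=C\CCCCCCCCCCC[C@@H](O)CC(=O)CC(C)=O
F3 | step 5 | tert-butyl (5R,17Z)-3-oxo-5-(triethylsilyloxy)hexacos-17-enoate | CCCCCCCC/C=C\CCCCCCCCCCC[C@@H](O[Si](CC)(CC)CC)CC(=O)CC(=O)OC(C)(C)C
F4 | step 5 | tert-butyl (5R,17Z)-2-acetyl-3-oxo-5-(triethylsilyloxy)hexacos-17-enoate | CCCCCCCC/C=C\CCCCCCCCCCC[C@@H](O[Si](CC)(CC)CC)CC(=O)C(C(C)=O)C(=O)OC(C)(C)C
F0 | step 3 | none | none
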